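Slowly, over days, the target rose in both earlier runs and then sank. I wanted to know what that slowness leaves of the charge in a richer flask.

| flask | starting material | remark | time |
|---|---|---|---|
| south-east | 10 mM | run made earlier |  |
| south-west | 15 mM | run made earlier |  |
| flask | 20 mM |  | 15 d |

- south-east (time / d: target / %): 1.25: 24; 2.08: 29; 3.00: 40; 5.00: 40; 8.00: 39; 12.0: 37; 20.0: 32
- south-west (time / d: target / %): 1.25: 22; 2.08: 30; 3.00: 31; 5.00: 35; 8.00: 33; 12.0: 34; 20.0: 30

(standard deviation of a reading: 1.5 percentage points)

- time, not beyond 15 d, at which the flask holds most target
- the amount of target, in percent of the starting material charged, at that time
- earliest time at which at least nineteen twentieths of that best amount are there, in d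
- latest time at which they still are, in d

- the numbers in the tables scatter with a standard deviation of 1.5 percentage points

I worked with the price, which is the reciprocal of the yield: parts of charge paid per part of target at the top. At 5.00 d the south-east run read 40%, a price of 2.50, and the south-west run read 35%, a price of 2.86. I supposed a loss that needs two molecules to meet, competing with a step that needs one, and took the price, as an approximation, as a straight line in the charge. Its rise per millimolar of charge is 0.0714 /mM, and the line starts from 1.79 at vanishing charge. For the flask with 20 mM this gave 3.21, so I expected 31.2% at the top, which I placed near 5.00 d, the time of the two readings used, with the window opening near 3.00 d.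

For the closing I used the fraction left. The south-east run kept 0.800 of its target from 5.00 d to 20.0 d, a fall of 0.0149 /d. Assuming the same fall in the flask, a loss of 5.00% from the top closes its window near 8.44 d.

The forecast put 28% at 6.5 d, with the window from 3.7 d to 12 d: “It is a flat peak, so its time is poorly fixed.”

The flask gave 30.7% at 4.79 d, with the window from 2.91 d to 7.96 d.

    2 starting material → homo dimer (k = 0.860 /M/h)
    target + released group → side product (k = 0.230 /M/h)
    starting material ⇌ target + released group (K = 0.220 M, k = 0.0200 /h)
    target ⇌ isomer of the product (K = 0.560, k = 0.140 /h)

The forecast's height held, but its window closed later than the flask's. The flask's price was 3.26 against my 3.21. For the neighbouring flask with 80 mM of starting material, all else held, the same line asks 7.50, which means 13.3% of target at the top. That neighbour gave 14.5%, so its price came in lower than the line, at 6.90.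

The readings are calculated from invented constants; the scatter is artificial.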